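The numbering follows benzofuran: O1, C2, C3 and C3a to C7a. Ring A is the arene, ring B the dihydrofuran, C1' the carbinol carbon on C5, and Cα the enal carbon on C2.
Cuts: the enal CHO goes back to a silylated CH2OH, both tiglate acyl–O bonds are cut, the C1' carbinol goes back to the C5 acetyl group, and ring B is finally cut at C2–C3 and O1–C2.
Enabling feature: C2 is the only ring-B atom that a salicylaldehyde lacks. It is bonded to both the aryl ether oxygen O1 and the carbinol carbon C3, so it can enter as one ylide carbon that already carries Cα(=CH2)CH2O.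
Forward order: ring A is bought and formylated, and ring B closes in one operation from the aldehyde and a chiral allyl sulfonium salt. Ketone reduction, double acylation, desilylation and oxidation follow.
Stereochemistry: C3 (S) and C2 (R, trans) come from the (2R,5R)-2,5-dimethylthiolane of the ylide and a stereospecific closure. C1' (R) comes from RuCl(p-cymene)[(R,R)-TsDPEN], and both E alkenes come from tiglic acid.

Key step: step 7

Assumption: the (2R,5R)-thiolane is taken to screen the same ylide face as in its established benzyl and 2-methylallyl ylide epoxidations of aromatic aldehydes, which lead to (S,S)-trans-oxiranes; such an oxirane opened at the alkenyl-bearing carbon with inversion maps onto (2R,3S).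

Step 1
Reactants: 1 4'-hydroxyacetophenone
Product: 2 5-acetyl-2-hydroxybenzaldehyde
Conditions: hexamethylenetetramine (1.2 equiv), CF3CO2H, 85 °C; 3 M aq. HCl, rt
Reagents that add atoms: hexamethylenetetramine C1N2CN3CN1CN(C2)C3 (formyl carbon); water O (formyl oxygen)
Why: Duff reaction (ortho-formylation of a phenol by protonated hexamethylenetetramine, then hydrolysis), in which the para position is blocked by the acetyl group, the two ortho positions are equivalent, and only a small excess of the amine holds the reaction at the monoaldehyde.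

Step 2
Reactants: 3 2-methylenepropane-1,3-diol
Product: 4 2-({[tert-butyl(dimethyl)silyl]oxy}methyl)prop-2-en-1-ol
Conditions: NaH (1.0 equiv), TBSCl (1.0 equiv), THF, 0 °C to rt
Reagents that add atoms: tert-butyldimethylsilyl chloride CC(C)(C)[Si](C)(C)Cl
Why: O-silylation of a symmetrical diol with one equivalent each of NaH and TBSCl in THF is a standard monoprotection, and since the two hydroxyls are equivalent only one monoether can form.

Step 3
Reactants: 4 2-({[tert-butyl(dimethyl)silyl]oxy}methyl)prop-2-en-1-ol
Product: 5 {[2-(bromomethyl)prop-2-en-1-yl]oxy}(tert-butyl)dimethylsilane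
Conditions: CBr4, PPh3, CH2Cl2, 0 °C
Reagents that add atoms: carbon tetrabromide BrC(Br)(Br)Br
Why: Appel bromination runs under neutral conditions that spare the silyl ether, and direct and allylically transposed substitution lead to the same bromide.

Step 4
Reactants: 6 (2S,5S)-hexane-2,5-diol
Product: 7 (2S,5S)-hexane-2,5-diyl dimethanesulfonate
Conditions: MsCl, Et3N, CH2Cl2, −20 to 0 °C
Reagents that add atoms: methanesulfonyl chloride CS(=O)(=O)Cl
Why: Mesylate formation takes place at oxygen, breaks no C–O bond, and so keeps both S centres.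

Step 5
Reactants: 7 (2S,5S)-hexane-2,5-diyl dimethanesulfonate
Product: 8 (2R,5R)-2,5-dimethylthiolane
Conditions: Na2S·9H2O, EtOH, rt
Reagents that add atoms: Na2S [Na+].[Na+].[S-2]
Why: Double SN2 thioetherification, the second displacement closing the thiolane 5-exo-tet, inverts each carbon once, so the (S,S)-dimesylate gives the (R,R)-thiolane.

Step 6
Reactants: 5 {[2-(bromomethyl)prop-2-en-1-yl]oxy}(tert-butyl)dimethylsilane; 8 (2R,5R)-2,5-dimethylthiolane
Product: 9 (2R,5R)-1-[2-({[tert-butyl(dimethyl)silyl]oxy}methyl)prop-2-en-1-yl]-2,5-dimethylthiolan-1-ium bromide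
Conditions: acetone (3 M), rt, dark, 72 h; trituration with Et2O
Reagents that add atoms: none
Why: S-alkylation of a dialkyl sulfide by a reactive allylic bromide (sulfonium salt formation) is driven by precipitation of the salt, and because the two lone pairs of the twofold-symmetric sulfide are homotopic, sulfur is no stereocentre and a single salt results.

Step 7
Reactants: 2 5-acetyl-2-hydroxybenzaldehyde; 9 (2R,5R)-1-[2-({[tert-butyl(dimethyl)silyl]oxy}methyl)prop-2-en-1-yl]-2,5-dimethylthiolan-1-ium bromide
Product: 12 1-[(2R,3S)-2-(3-{[tert-butyl(dimethyl)silyl]oxy}prop-1-en-2-yl)-3-hydroxy-2,3-dihydro-1-benzofuran-5-yl]ethan-1-one, via allyl ylide 10 (not isolated), via trans-vinyl oxirane 11 (not isolated)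
Conditions: Cs2CO3 (2.5 equiv), MeCN, 0 °C to rt, then 40 °C
Reagents that add atoms: none
Why: Proposed new method: Cs2CO3 converts 2 into its phenoxide and 9 into the allyl ylide 10, whose α-carbon adds to the formyl carbon (C2–C3 bond); the new alkoxide expels the thiolane from the anti-periplanar conformer to give the trans-vinyl oxirane 11, and the ortho phenoxide then opens 11 at its allylic carbon with inversion (O1–C2 bond). The closest known reaction types are the (4+1) annulation of salicylaldehydes with sulfoxonium or stabilised sulfonium ylides to trans-2-substituted 2,3-dihydrobenzofuran-3-ols and the asymmetric Johnson–Corey–Chaykovsky epoxidation of aromatic aldehydes with 2-substituted allyl ylides of this thiolane; joining the two on a free phenol is the untested part. The transient oxirane closes 3-exo-tet and ring B closes by a 5-endo-tet oxirane opening, viable because the only alternative (4-exo at C3) is strained and the breaking C2–O bond is allylic, as in the known cyclisation of ortho-hydroxyaryl oxiranes to 2,3-dihydrobenzofuran-3-ols. C3 is fixed in the addition: the twofold-symmetric thiolane gives a single salt, one of its methyl groups screens one face of the ylide, and the anti adduct goes on to the oxirane while the syn adduct reverts, which should give the (S,S)-oxirane and hence 3S. C2 follows stereospecifically from two successive inversions at the ylide carbon, which places the alkenyl group trans to the hydroxyl and gives 2R. The step needs attack at the aldehyde and not at the aryl methyl ketone (an aldehyde is far more electrophilic and less hindered), α- and not γ-attack of the ylide (charge is highest next to sulfur), SN2 and not SN2' opening (five- against seven-membered ring), and a phenoxide too weak to displace the thiolane before the alkoxide does (secured by the para acetyl group).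

Step 8
Reactants: 12 1-[(2R,3S)-2-(3-{[tert-butyl(dimethyl)silyl]oxy}prop-1-en-2-yl)-3-hydroxy-2,3-dihydro-1-benzofuran-5-yl]ethan-1-one
Product: 13 (2R,3S)-2-(3-{[tert-butyl(dimethyl)silyl]oxy}prop-1-en-2-yl)-5-[(1R)-1-hydroxyethyl]-2,3-dihydro-1-benzofuran-3-ol
Conditions: RuCl(p-cymene)[(R,R)-TsDPEN] (1 mol %), HCO2H–Et3N (5:2), EtOAc, 30 °C
Reagents that add atoms: none
Why: Noyori–Ikariya asymmetric transfer hydrogenation of an aryl methyl ketone, in which the (R,R)-catalyst sets C1' as R under catalyst control (the ring-B centres are remote), formic acid makes hydride delivery irreversible so that the C3 carbinol is not equilibrated, the alkene and silyl ether are inert, any antipodal ring-B material becomes a separable diastereomer, and the reduction is safe only now because O1 is an ether and can no longer expel a C1' leaving group as a para-quinone methide.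

Step 9
Reactants: 13 (2R,3S)-2-(3-{[tert-butyl(dimethyl)silyl]oxy}prop-1-en-2-yl)-5-[(1R)-1-hydroxyethyl]-2,3-dihydro-1-benzofuran-3-ol; 14 tiglic acid, (2E)-2-methylbut-2-enoic acid
Product: 15 (1R)-1-[(2R,3S)-2-(3-{[tert-butyl(dimethyl)silyl]oxy}prop-1-en-2-yl)-3-{[(2E)-2-methylbut-2-enoyl]oxy}-2,3-dihydro-1-benzofuran-5-yl]ethyl (2E)-2-methylbut-2-enoate
Conditions: 14 (3 equiv), DCC (3 equiv), DMAP (0.5 equiv), CH2Cl2, 0 °C to rt
Reagents that add atoms: none
Why: Steglich esterification acylates both secondary benzylic alcohols at oxygen with retention at C3 and C1', the E geometry comes with 14 and is the thermodynamically favoured one, and base-induced loss of the C3 ester is disfavoured because H2 and the C3 oxygen are syn in the trans series.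

Step 10
Reactants: 15 (1R)-1-[(2R,3S)-2-(3-{[tert-butyl(dimethyl)silyl]oxy}prop-1-en-2-yl)-3-{[(2E)-2-methylbut-2-enoyl]oxy}-2,3-dihydro-1-benzofuran-5-yl]ethyl (2E)-2-methylbut-2-enoate
Product: 16 (1R)-1-[(2R,3S)-2-(3-hydroxyprop-1-en-2-yl)-3-{[(2E)-2-methylbut-2-enoyl]oxy}-2,3-dihydro-1-benzofuran-5-yl]ethyl (2E)-2-methylbut-2-enoate
Conditions: HF·pyridine, pyridine, THF, 0 °C to rt
Reagents that add atoms: none
Why: Fluoride-mediated cleavage of a primary tert-butyldimethylsilyl ether is driven by Si–F bond formation, and the pyridine buffer keeps the medium too weakly acidic to ionise the benzylic esters and too weakly basic to cleave or shift them.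

Step 11
Reactants: 16 (1R)-1-[(2R,3S)-2-(3-hydroxyprop-1-en-2-yl)-3-{[(2E)-2-methylbut-2-enoyl]oxy}-2,3-dihydro-1-benzofuran-5-yl]ethyl (2E)-2-methylbut-2-enoate
Product: 17 (1R)-1-[(2R,3S)-3-{[(2E)-2-methylbut-2-enoyl]oxy}-2-(3-oxoprop-1-en-2-yl)-2,3-dihydro-1-benzofuran-5-yl]ethyl (2E)-2-methylbut-2-enoate (CNP0292799.1)
Conditions: activated MnO2 (20 equiv), CH2Cl2, rt
Reagents that add atoms: none
Why: MnO2 oxidation, selective for allylic alcohols and run under neutral heterogeneous conditions, turns the only free hydroxyl into the 2-substituted acrolein as the last operation, so that the enal meets no base or nucleophile and no stereocentre is touched.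

Compound list
1 | 4'-hydroxyacetophenone | CC(=O)c1ccc(O)cc1 | starting material
2 | 5-acetyl-2-hydroxybenzaldehyde | CC(=O)c1ccc(O)c(C=O)c1 | intermediate
3 | 2-methylenepropane-1,3-diol | C=C(CO)CO | starting material
4 | 2-({[tert-butyl(dimethyl)silyl]oxy}methyl)prop-2-en-1-ol | C=C(CO)CO[Si](C)(C)C(C)(C)C | intermediate
5 | {[2-(bromomethyl)prop-2-en-1-yl]oxy}(tert-butyl)dimethylsilane | C=C(CBr)CO[Si](C)(C)C(C)(C)C | intermediate
6 | (2S,5S)-hexane-2,5-diol | C[C@H](O)CC[C@H](C)O | starting material
7 | (2S,5S)-hexane-2,5-diyl dimethanesulfonate | C[C@H](OS(C)(=O)=O)CC[C@H](C)OS(C)(=O)=O | intermediate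
8 | (2R,5R)-2,5-dimethylthiolane | C[C@@H]1CC[C@@H](C)S1 | intermediate
9 | (2R,5R)-1-[2-({[tert-butyl(dimethyl)silyl]oxy}methyl)prop-2-en-1-yl]-2,5-dimethylthiolan-1-ium bromide | C[C@@H]1CC[C@@H](C)[S+]1CC(=C)CO[Si](C)(C)C(C)(C)C.[Br-] | intermediate
10 | allyl ylide of 9, deprotonated at the S-bound allylic carbon (not isolated) | C[C@@H]1CC[C@@H](C)[S+]1[CH-]C(=C)CO[Si](C)(C)C(C)(C)C | intermediate
11 | 1-{3-[(2S,3S)-3-(3-{[tert-butyl(dimethyl)silyl]oxy}prop-1-en-2-yl)oxiran-2-yl]-4-hydroxyphenyl}ethan-1-one, present as its cesium phenoxide (not isolated) | CC(=O)c1ccc(O)c(c1)[C@@H]2O[C@H]2C(=C)CO[Si](C)(C)C(C)(C)C | intermediate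
12 | 1-[(2R,3S)-2-(3-{[tert-butyl(dimethyl)silyl]oxy}prop-1-en-2-yl)-3-hydroxy-2,3-dihydro-1-benzofuran-5-yl]ethan-1-one | C=C(CO[Si](C)(C)C(C)(C)C)[C@H]1Oc2ccc(C(C)=O)cc2[C@@H]1O | intermediate
13 | (2R,3S)-2-(3-{[tert-butyl(dimethyl)silyl]oxy}prop-1-en-2-yl)-5-[(1R)-1-hydroxyethyl]-2,3-dihydro-1-benzofuran-3-ol | C=C(CO[Si](C)(C)C(C)(C)C)[C@H]1Oc2ccc([C@@H](C)O)cc2[C@@H]1O | intermediate
14 | tiglic acid, (2E)-2-methylbut-2-enoic acid | C/C=C(\C)C(=O)O | starting material
15 | (1R)-1-[(2R,3S)-2-(3-{[tert-butyl(dimethyl)silyl]oxy}prop-1-en-2-yl)-3-{[(2E)-2-methylbut-2-enoyl]oxy}-2,3-dihydro-1-benzofuran-5-yl]ethyl (2E)-2-methylbut-2-enoate | C=C(CO[Si](C)(C)C(C)(C)C)[C@H]1Oc2ccc([C@@H](C)OC(=O)/C(C)=C/C)cc2[C@@H]1OC(=O)/C(C)=C/C | intermediate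
16 | (1R)-1-[(2R,3S)-2-(3-hydroxyprop-1-en-2-yl)-3-{[(2E)-2-methylbut-2-enoyl]oxy}-2,3-dihydro-1-benzofuran-5-yl]ethyl (2E)-2-methylbut-2-enoate | C=C(CO)[C@H]1Oc2ccc([C@@H](C)OC(=O)/C(C)=C/C)cc2[C@@H]1OC(=O)/C(C)=C/C | intermediate
17 | (1R)-1-[(2R,3S)-3-{[(2E)-2-methylbut-2-enoyl]oxy}-2-(3-oxoprop-1-en-2-yl)-2,3-dihydro-1-benzofuran-5-yl]ethyl (2E)-2-methylbut-2-enoate | C=C(C=O)[C@H]1Oc2ccc([C@@H](C)OC(=O)/C(C)=C/C)cc2[C@@H]1OC(=O)/C(C)=C/C | target

Total step count: 11.
Longest linear sequence: 8 steps (steps 4 to 11 from 6, or steps 2, 3 and 6 to 11 from 3).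

Steps most likely to fail

Step 7. The phenoxide may attack the sulfonium-bearing carbon of the first adducts directly (5-exo-tet) instead of waiting for oxirane formation.
- This shortcut would send the anti adduct into the cis series and the syn adduct into the antipodal trans series, so both diastereo- and enantioselectivity would erode.
- O-allylation of the phenoxide by the salt, a [2,3]-shift after deprotonation at a ring methine, and aldol self-condensation of the keto aldehyde would each cost material.

The fallback uncouples the two bond formations into individually known operations, sets out from 2 and 9, and returns at 12. Compound 2 is silylated (i-Pr3SiCl, imidazole, DMF) to 5-acetyl-2-[(triisopropylsilyl)oxy]benzaldehyde F1. Ylide 10, preformed from 9 with KN(SiMe3)2 in THF at −78 °C, then epoxidises F1 in the established asymmetric Johnson–Corey–Chaykovsky manner. This gives 1-{3-[(2S,3S)-3-(3-{[tert-butyl(dimethyl)silyl]oxy}prop-1-en-2-yl)oxiran-2-yl]-4-[(triisopropylsilyl)oxy]phenyl}ethan-1-one F2, which is purified and assayed. Bu4NF (1.0 equiv, THF, −20 to 0 °C) removes only the aryl silyl ether. The phenoxide of 11 released in this way opens the oxirane at the allylic carbon and gives 12.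

Step 9. Acylation at the more hindered C3 hydroxyl may be slow enough for the activated acid to rearrange to an unreactive acylurea. In addition, the electron-rich ring of the diol favours ionisation at C3 or C1', with epimerisation or loss of tiglic acid and aromatisation of ring B.

The fallback stages the two acylations around the reduction, sets out from 12, and returns at 15. The C3 hydroxyl is acylated while the ring is still electron-poor, using (2E)-2-methylbut-2-enoyl chloride and pyridine in CH2Cl2 at 0 °C. The product is (2R,3S)-5-acetyl-2-(3-{[tert-butyl(dimethyl)silyl]oxy}prop-1-en-2-yl)-2,3-dihydro-1-benzofuran-3-yl (2E)-2-methylbut-2-enoate F3. Transfer hydrogenation under the conditions of step 8 gives (2R,3S)-2-(3-{[tert-butyl(dimethyl)silyl]oxy}prop-1-en-2-yl)-5-[(1R)-1-hydroxyethyl]-2,3-dihydro-1-benzofuran-3-yl (2E)-2-methylbut-2-enoate F4. The unhindered C1' hydroxyl is then acylated with the same acid chloride to give 15.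

Step 10. During desilylation the benzylic esters may ionise (racemisation at C1', loss of tiglic acid from C3 with aromatisation). An acyl group may also shift to the freed primary hydroxyl.

The fallback removes the silyl group before any ester is present, sets out from 13, and returns at 17. Bu4NF in THF converts 13 into (2R,3S)-5-[(1R)-1-hydroxyethyl]-2-(3-hydroxyprop-1-en-2-yl)-2,3-dihydro-1-benzofuran-3-ol F5. TEMPO (catalytic) with PhI(OAc)2 in CH2Cl2 oxidises the primary allylic alcohol in preference to the two secondary ones. This gives 2-{(2R,3S)-3-hydroxy-5-[(1R)-1-hydroxyethyl]-2,3-dihydro-1-benzofuran-2-yl}prop-2-enal F6. Double Steglich esterification with 14 under the conditions of step 9 then gives 17.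

Further compounds
F1 | step 7 | 5-acetyl-2-[(triisopropylsilyl)oxy]benzaldehyde | CC(=O)c1ccc(O[Si](C(C)C)(C(C)C)C(C)C)c(C=O)c1
F2 | step 7 | 1-{3-[(2S,3S)-3-(3-{[tert-butyl(dimethyl)silyl]oxy}prop-1-en-2-yl)oxiran-2-yl]-4-[(triisopropylsilyl)oxy]phenyl}ethan-1-one | CC(=O)c1ccc(O[Si](C(C)C)(C(C)C)C(C)C)c(c1)[C@@H]2O[C@H]2C(=C)CO[Si](C)(C)C(C)(C)C
F3 | step 9 | (2R,3S)-5-acetyl-2-(3-{[tert-butyl(dimethyl)silyl]oxy}prop-1-en-2-yl)-2,3-dihydro-1-benzofuran-3-yl (2E)-2-methylbut-2-enoate | C=C(CO[Si](C)(C)C(C)(C)C)[C@H]1Oc2ccc(C(C)=O)cc2[C@@H]1OC(=O)/C(C)=C/C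
F4 | step 9 | (2R,3S)-2-(3-{[tert-butyl(dimethyl)silyl]oxy}prop-1-en-2-yl)-5-[(1R)-1-hydroxyethyl]-2,3-dihydro-1-benzofuran-3-yl (2E)-2-methylbut-2-enoate | C=C(CO[Si](C)(C)C(C)(C)C)[C@H]1Oc2ccc([C@@H](C)O)cc2[C@@H]1OC(=O)/C(C)=C/C
F5 | step 10 | (2R,3S)-5-[(1R)-1-hydroxyethyl]-2-(3-hydroxyprop-1-en-2-yl)-2,3-dihydro-1-benzofuran-3-ol | C=C(CO)[C@H]1Oc2ccc([C@@H](C)O)cc2[C@@H]1O
F6 | step 10 | 2-{(2R,3S)-3-hydroxy-5-[(1R)-1-hydroxyethyl]-2,3-dihydro-1-benzofuran-2-yl}prop-2-enal | C=C(C=O)[C@H]1Oc2ccc([C@@H](C)O)cc2[C@@H]1O
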